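**Plan**
- Retrosynthesis: the C1' carboxyl carbon of ring B is traced back to the aryl-bound carbon of a cinnamate alkene (oxidative cleavage, then aldehyde oxidation).
- The C6'–propyl and C1'–vinyl bonds are then cut together, back to a C1' aryl iodide that carries methoxy at C2' and a free C–H at C6'. This is the pattern that allows one ortho alkylation followed by ipso vinylation under palladium/norbornene relay.
- The depside C(=O)–O bond is cut next, and the ring A carboxyl is traced to a formyl group placed on olivetol dimethyl ether.
- Forward: ring A acid from olivetol (3 steps); iodophenol by halogen exchange (1 step); esterification; relay coupling; alkene cleavage; Pinnick oxidation. Both benzene rings are bought and no ring is formed.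
- Stereochemistry: the target has no stereocentre. The E alkene of the relay product comes from syn β-hydride elimination and is destroyed in the next step.

Key step: step 6

Remark: diol 13, which forms in passing in step 7, is racemic and is drawn as one enantiomer; the same holds for F5.

**Step 1**
Reactants: 1 olivetol (5-pentylbenzene-1,3-diol)
Product: 2 1,3-dimethoxy-5-pentylbenzene
Conditions: MeI, K2CO3, acetone, reflux
Reagents that add atoms: iodomethane, CI
Why: Williamson etherification of both phenols under carbonate in acetone, where O-alkylation should dominate over ring C-methylation.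

**Step 2**
Reactants: 2 1,3-dimethoxy-5-pentylbenzene
Product: 4 2,4-dimethoxy-6-pentylbenzaldehyde, via iminium chloride 3 (not isolated)
Conditions: POCl3, DMF, 0 °C to 70 °C; then H2O, rt
Reagents that add atoms: N,N-dimethylformamide, CN(C)C=O; water, O
Why: Vilsmeier–Haack formylation, expected to go to the ring position para to one methoxy and ortho to the other rather than the more crowded site between the two methoxy groups; hydrolysis of iminium salt 3 releases the aldehyde.

**Step 3**
Reactants: 4 2,4-dimethoxy-6-pentylbenzaldehyde
Product: 5 2,4-dimethoxy-6-pentylbenzoic acid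
Conditions: NaClO2, NaH2PO4, 2-methyl-2-butene, t-BuOH/H2O, rt
Reagents that add atoms: sodium chlorite, [Na+].[O-]Cl=O
Why: Pinnick oxidation tolerates di-ortho-substituted aryl aldehydes, and the alkene scavenger removes hypochlorous acid before it can chlorinate the electron-rich ring.

**Step 4**
Reactants: 6 4-bromo-3-methoxyphenol
Product: 7 4-iodo-3-methoxyphenol
Conditions: CuI (5 mol %), trans-N,N'-dimethylcyclohexane-1,2-diamine (10 mol %), NaI (2 equiv), 1,4-dioxane, 110 °C
Reagents that add atoms: sodium iodide, [Na+].[I-]
Why: copper-catalysed aromatic Finkelstein exchange, driven by precipitation of sodium bromide from dioxane; no base is present, so the phenol stays protonated and Ullmann etherification should not compete.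

**Step 5**
Reactants: 5 2,4-dimethoxy-6-pentylbenzoic acid; 7 4-iodo-3-methoxyphenol
Product: 9 4-iodo-3-methoxyphenyl 2,4-dimethoxy-6-pentylbenzoate, via mixed anhydride 8 (not isolated)
Conditions: (CF3CO)2O, toluene, 0 °C to rt (acid and anhydride premixed, then 7 added)
Reagents that add atoms: none
Why: trifluoroacetic anhydride esterification, the standard depside coupling for di-ortho-substituted benzoic acids; mixed anhydride 8 ionises to a hindered acylium ion that the phenol oxygen captures.

**Step 6**
Reactants: 9 4-iodo-3-methoxyphenyl 2,4-dimethoxy-6-pentylbenzoate; 10 1-iodopropane; 11 methyl acrylate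
Product: 12 methyl (E)-3-[4-(2,4-dimethoxy-6-pentylbenzoyloxy)-2-methoxy-6-propylphenyl]prop-2-enoate
Conditions: Pd(OAc)2 (10 mol %), P(2-furyl)3 (20 mol %), norbornene (2 equiv), Cs2CO3 (3 equiv), 10 (4 equiv), 11 (2 equiv), MeCN, 85 °C, sealed vessel
Reagents that add atoms: none
Why: Zerovalent palladium inserts into the C1'–I bond, norbornene undergoes syn carbopalladation, and the norbornylpalladium, which has no accessible syn β-hydrogen, palladates the C6'–H bond with carbonate assistance to give a five-membered aryl–norbornyl palladacycle. Oxidative addition of 1-iodopropane raises this to tetravalent palladium, and aryl–alkyl reductive elimination forms the C6'–propyl bond. With C2' (methoxy) and C6' (propyl) both occupied, steric pressure expels norbornene by β-carbon elimination, and the resulting divalent arylpalladium at C1' ends in a Mizoroki–Heck reaction with methyl acrylate. This is the Catellani reaction of ortho-substituted aryl iodides with primary alkyl iodides and acrylates; the palladacycle is transient, so no ring of the product is closed and no stereocentre is made, and the E geometry follows from syn insertion and syn β-hydride elimination. The step needs exactly one alkylation, at C6', and vinylation only after it: the C2' methoxy blocks the second ortho site, and excess norbornene should insert faster than the acrylate, which holds back direct Heck coupling. The depside carbonyl is flanked by methoxy and pentyl on ring A and should therefore resist carbonate at this temperature.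

**Step 7**
Reactants: 12 methyl (E)-3-[4-(2,4-dimethoxy-6-pentylbenzoyloxy)-2-methoxy-6-propylphenyl]prop-2-enoate
Product: 14 4-formyl-3-methoxy-5-propylphenyl 2,4-dimethoxy-6-pentylbenzoate, via diol 13 (not isolated)
Conditions: OsO4 (2 mol %), NaIO4 (4 equiv), 2,6-lutidine (2 equiv), 1,4-dioxane/H2O, rt
Reagents that add atoms: osmium tetroxide, O=[Os](=O)(=O)=O (delivers the oxygen atom and is re-oxidised by sodium periodate, [Na+].[O-]I(=O)(=O)=O)
Why: Lemieux–Johnson cleavage, in which syn dihydroxylation gives diol 13 and periodate splits it to the aryl aldehyde and methyl glyoxylate; 2,6-lutidine suppresses over-oxidation, and the near-neutral medium leaves the depside ester alone.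

**Step 8**
Reactants: 14 4-formyl-3-methoxy-5-propylphenyl 2,4-dimethoxy-6-pentylbenzoate
Product: 15 4-(2,4-dimethoxy-6-pentylbenzoyloxy)-2-methoxy-6-propylbenzoic acid (target)
Conditions: NaClO2, NaH2PO4, 2-methyl-2-butene, t-BuOH/H2O, rt
Reagents that add atoms: sodium chlorite, [Na+].[O-]Cl=O
Why: Pinnick oxidation of the hindered aldehyde under buffered, mildly acidic conditions gives the free acid directly, so no ester hydrolysis that would endanger the depside bond is needed.

**Compound list**
1 | olivetol (5-pentylbenzene-1,3-diol) | CCCCCc1cc(O)cc(O)c1 | starting material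
2 | 1,3-dimethoxy-5-pentylbenzene | CCCCCc1cc(OC)cc(OC)c1 | intermediate
3 | N-[(2,4-dimethoxy-6-pentylphenyl)methylidene]-N-methylmethanaminium chloride | CCCCCc1cc(OC)cc(OC)c1C=[N+](C)C.[Cl-] | intermediate
4 | 2,4-dimethoxy-6-pentylbenzaldehyde | CCCCCc1cc(OC)cc(OC)c1C=O | intermediate
5 | 2,4-dimethoxy-6-pentylbenzoic acid | CCCCCc1cc(OC)cc(OC)c1C(=O)O | intermediate
6 | 4-bromo-3-methoxyphenol | COc1cc(O)ccc1Br | starting material
7 | 4-iodo-3-methoxyphenol | COc1cc(O)ccc1I | intermediate
8 | 2,4-dimethoxy-6-pentylbenzoic trifluoroacetic anhydride | CCCCCc1cc(OC)cc(OC)c1C(=O)OC(=O)C(F)(F)F | intermediate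
9 | 4-iodo-3-methoxyphenyl 2,4-dimethoxy-6-pentylbenzoate | CCCCCc1cc(OC)cc(OC)c1C(=O)Oc1ccc(I)c(OC)c1 | intermediate
10 | 1-iodopropane | CCCI | starting material
11 | methyl acrylate | C=CC(=O)OC | starting material
12 | methyl (E)-3-[4-(2,4-dimethoxy-6-pentylbenzoyloxy)-2-methoxy-6-propylphenyl]prop-2-enoate | CCCCCc1cc(OC)cc(OC)c1C(=O)Oc1cc(CCC)c(/C=C/C(=O)OC)c(OC)c1 | intermediate
13 | methyl (2RS,3SR)-3-[4-(2,4-dimethoxy-6-pentylbenzoyloxy)-2-methoxy-6-propylphenyl]-2,3-dihydroxypropanoate (racemic, one enantiomer drawn) | CCCCCc1cc(OC)cc(OC)c1C(=O)Oc1cc(CCC)c([C@@H](O)[C@H](O)C(=O)OC)c(OC)c1 | intermediate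
14 | 4-formyl-3-methoxy-5-propylphenyl 2,4-dimethoxy-6-pentylbenzoate | CCCCCc1cc(OC)cc(OC)c1C(=O)Oc1cc(CCC)c(C=O)c(OC)c1 | intermediate
15 | 4-(2,4-dimethoxy-6-pentylbenzoyloxy)-2-methoxy-6-propylbenzoic acid | CCCCCc1cc(OC)cc(OC)c1C(=O)Oc1cc(CCC)c(C(=O)O)c(OC)c1 | target

**Count**
Total steps: 8. Longest linear sequence: 7 steps (steps 1, 2, 3, 5, 6, 7, 8, from olivetol).

**Steps most likely to fail**

Step 6. The depside ester may be lost to carbonate at 85 °C, or direct Heck coupling at C1' may outrun the norbornene relay if base and norbornene loadings have to be kept low to spare the ester. Fallback: run the relay before the depside bond exists.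
- The fallback sets out from 7, which with chloromethyl methyl ether and iPr2NEt in CH2Cl2 should give 1-iodo-2-methoxy-4-(methoxymethoxy)benzene F1.
- The same Pd(OAc)2/P(2-furyl)3/norbornene/Cs2CO3 relay with 10 and 11, now free to use a larger excess of norbornene and base, should give methyl (E)-3-[2-methoxy-4-(methoxymethoxy)-6-propylphenyl]prop-2-enoate F2.
- HCl in MeOH at 40 °C should remove the acetal to give methyl (E)-3-(4-hydroxy-2-methoxy-6-propylphenyl)prop-2-enoate F3.
- Esterification of F3 with acid 5 through mixed anhydride 8 ((CF3CO)2O, toluene) comes back to the route at 12.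

Step 7. Osmylation of the electron-poor acrylate double bond, shielded by two ortho substituents, may be slow, leaving the cleavage incomplete or letting the diol over-oxidise. Fallback: change the terminating olefin so that a more electron-rich alkene is cleaved.
- The fallback sets out from 9, which under the step 6 relay conditions with 10 and styrene in place of 11 should give the stilbene 3-methoxy-4-[(E)-2-phenylethenyl]-5-propylphenyl 2,4-dimethoxy-6-pentylbenzoate F4.
- OsO4/NaIO4/2,6-lutidine in dioxane/H2O should then pass through 4-[(1RS,2RS)-1,2-dihydroxy-2-phenylethyl]-3-methoxy-5-propylphenyl 2,4-dimethoxy-6-pentylbenzoate F5 and release benzaldehyde, coming back to the route at 14.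

Step 5. The acylium ion may acylate the electron-rich iodophenol on carbon (Friedel–Crafts attack para to the methoxy group), or trifluoroacetylation of the phenol may outpace the slow transfer of the hindered acyl group. Fallback: pre-formed acid chloride and phenoxide under basic conditions, where only O-acylation is open.
- The fallback sets out from 5, which with (COCl)2 and catalytic DMF in CH2Cl2 should give 2,4-dimethoxy-6-pentylbenzoyl chloride F6.
- Adding F6 to the sodium phenoxide of 7 (NaH, THF, 0 °C to rt) comes back to the route at 9.

**Further compounds**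
F1 | step 6 | 1-iodo-2-methoxy-4-(methoxymethoxy)benzene | COCOc1ccc(I)c(OC)c1
F2 | step 6 | methyl (E)-3-[2-methoxy-4-(methoxymethoxy)-6-propylphenyl]prop-2-enoate | COCOc1cc(CCC)c(/C=C/C(=O)OC)c(OC)c1
F3 | step 6 | methyl (E)-3-(4-hydroxy-2-methoxy-6-propylphenyl)prop-2-enoate | COC(=O)/C=C/c1c(CCC)cc(O)cc1OC
F4 | step 7 | 3-methoxy-4-[(E)-2-phenylethenyl]-5-propylphenyl 2,4-dimethoxy-6-pentylbenzoate | CCCCCc1cc(OC)cc(OC)c1C(=O)Oc1cc(CCC)c(/C=C/c2ccccc2)c(OC)c1
F5 | step 7 | 4-[(1RS,2RS)-1,2-dihydroxy-2-phenylethyl]-3-methoxy-5-propylphenyl 2,4-dimethoxy-6-pentylbenzoate (racemic, one enantiomer drawn) | CCCCCc1cc(OC)cc(OC)c1C(=O)Oc1cc(CCC)c([C@H]([C@@H](c2ccccc2)O)O)c(OC)c1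
F6 | step 5 | 2,4-dimethoxy-6-pentylbenzoyl chloride | CCCCCc1cc(OC)cc(OC)c1C(Cl)=O
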